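**Strategy.** The depside is cut at the ester bond between the ring A carbonyl and O-4' of ring B, and ring B is then assembled from two acyclic pieces in one photochemical and thermal cascade. The precursor is an (E)-configured diazo enone carrying the future C1' ester and C6' methyl; its partner, a siloxypropyne, brings C3', the C3' methyl and C4'. The cascade exploits the resorcinol pattern of ring B, in which the C3' methyl lies between O-2' and O-4': four ring bonds form, O-2' emerges as a free phenol beside the ester and O-4' as a silyl ether, which labels the site where ring A is attached.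

Key step: step 4

Remark: the target has no stereocenter, so only the E geometry of the enoate must be controlled. C1–C6 denote the chlorinated acyl ring A and C1'–C6' the methyl benzoate ring B (C1' bears CO2Me). Ethyl acetate supplies only two of the three propyne carbons, so the third is taken from dibromomethane.

**Step 1**
Reactants: 1 butane-2,3-dione (biacetyl); 2 methyl (triphenylphosphoranylidene)acetate
Product: 3 methyl (E)-3-methyl-4-oxopent-2-enoate
Conditions: 1 (2 equiv), CH2Cl2, 0 °C → rt
Reagents that add atoms: none
Why: Wittig olefination with a stabilised ylide, in which the excess of diketone limits the reaction to one carbonyl and the stabilised ylide should place the ester trans to the acetyl group (E).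

**Step 2**
Reactants: 3 methyl (E)-3-methyl-4-oxopent-2-enoate
Product: 5 methyl (E)-5-diazo-3-methyl-4-oxopent-2-enoate, via trifluoroacetyl diketone 4 (not isolated)
Conditions: LiN(SiMe3)2, THF, −78 °C; CF3CO2CH2CF3, −78 °C; aq HCl work-up, crude 4 taken on at once; then p-ABSA, Et3N, H2O (1 equiv), MeCN, rt
Reagents that add atoms: 4-acetamidobenzenesulfonyl azide (p-ABSA), CC(=O)Nc1ccc(cc1)S(=O)(=O)N=[N+]=[N-] (supplies N2); 2,2,2-trifluoroethyl trifluoroacetate, O=C(OCC(F)(F)F)C(F)(F)F (its CF3CO group is carried only by 4)
Why: Detrifluoroacetylative diazo transfer (Regitz-type), in which kinetic deprotonation takes the acetyl methyl (the only enolisable position of the ketone), Claisen trifluoroacetylation activates it, and the trifluoroacetyl group leaves on the sulfonamide nitrogen, so the enoate and its E geometry should stay untouched.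

**Step 3**
Reactants: 6 ethyl acetate
Product: 9 triisopropyl(prop-1-yn-1-yloxy)silane, via dibromo enolate 7 (not isolated), via lithium ynolate 8 (not isolated)
Conditions: CH2Br2, lithium 2,2,6,6-tetramethylpiperidide (2.1 equiv), THF, −78 °C; add 6; then n-BuLi, −78 °C → rt; then iPr3SiOTf, −78 → 0 °C
Reagents that add atoms: dibromomethane, BrCBr (one alkyne carbon); triisopropylsilyl trifluoromethanesulfonate, CC(C)[Si](OS(=O)(=O)C(F)(F)F)(C(C)C)C(C)C
Why: Kowalski ester homologation stopped at the ynolate stage, in which dibromomethyllithium acylation gives enolate 7, bromine–lithium exchange triggers a carbenoid 1,2-shift to ynolate 8, and the bulky silyl triflate should silylate 8 on oxygen.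

**Step 4**
Reactants: 5 methyl (E)-5-diazo-3-methyl-4-oxopent-2-enoate; 9 triisopropyl(prop-1-yn-1-yloxy)silane
Product: 14 methyl 2-hydroxy-3,6-dimethyl-4-(triisopropylsilyloxy)benzoate, via vinylketene 10 (not isolated), via vinylcyclobutenone 11 (not isolated), via dienylketene 12 (not isolated), via cyclohexadienone 13 (not isolated)
Conditions: 9 (1.3 equiv), ClCH2CH2Cl (degassed, dilute), hν (Hg lamp, Pyrex filter, λ > 300 nm), rt; then 80 °C
Reagents that add atoms: none
Why: This is a Danheiser benzannulation in its diazo ketone and siloxyalkyne variant. Light expels N2 from 5 and the alkenyl group shifts (photochemical Wolff rearrangement, bond C5'–C6') to give vinylketene 10, whose ketene C=C adds to alkyne 9 in a [2+2] cycloaddition (bonds C2'–C3' and C4'–C5') to give cyclobutenone 11. Heating opens 11 by four-electron conrotatory electrocyclic cleavage to dienylketene 12, and ring B is closed by thermal six-electron disrotatory electrocyclisation (bond C1'–C2') to dienone 13, which enolises to the aromatic product. No stereocenter is formed. The step needs one regiochemistry in the [2+2] event, and the oxygen-polarised alkyne secures it: its nucleophilic methyl-bearing carbon bonds to the ketene carbonyl carbon, which puts the methyl at C3' between the two oxygens and leaves the silyl group on O-4'. The E enoate, which irradiation above 300 nm is meant to preserve, holds the ester on the outer side of the closing triene, away from the ketene.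

**Step 5**
Reactants: 15 2,4-dihydroxy-3,6-dimethylbenzoic acid (3-methylorsellinic acid)
Product: 16 5-chloro-2,4-dihydroxy-3,6-dimethylbenzoic acid
Conditions: SO2Cl2 (1.05 equiv), Et2O, 0 °C, dark
Reagents that add atoms: sulfuryl chloride, O=S(=O)(Cl)Cl
Why: Electrophilic aromatic chlorination, in which C5 is the only unsubstituted ring position and is activated by the ortho and para hydroxyls, so one equivalent of reagent at low temperature should give the monochloride without loss of CO2.

**Step 6**
Reactants: 16 5-chloro-2,4-dihydroxy-3,6-dimethylbenzoic acid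
Product: 18 5-chloro-2,4-bis(methoxymethoxy)-3,6-dimethylbenzoic acid, via tris-MOM ester 17 (not isolated)
Conditions: NaH (3.5 equiv), MOMCl (3.5 equiv), THF–DMF, 0 °C → rt; then 2 M aq NaOH, MeOH, 50 °C; cold dilute HCl to pH 3
Reagents that add atoms: chloromethyl methyl ether (MOMCl), COCCl; sodium hydroxide, [Na+].[OH-] (one carboxyl oxygen if the ester is cleaved at the acyl carbon)
Why: Williamson-type O-alkylation of the carboxylate and both phenoxides gives 17, and saponification should then cleave only the acylal-type MOM ester because aryl MOM ethers are stable to base.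

**Step 7**
Reactants: 18 5-chloro-2,4-bis(methoxymethoxy)-3,6-dimethylbenzoic acid
Product: 19 5-chloro-2,4-bis(methoxymethoxy)-3,6-dimethylbenzoyl fluoride
Conditions: cyanuric fluoride, pyridine, CH2Cl2, −10 °C → rt
Reagents that add atoms: cyanuric fluoride (2,4,6-trifluoro-1,3,5-triazine), Fc1nc(F)nc(F)n1
Why: Deoxyfluorination of a carboxylic acid to the acyl fluoride under non-acidic conditions should spare the MOM ethers, and a doubly ortho-substituted benzoyl fluoride is stable enough to isolate without closing onto the neighbouring MOM oxygen.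

**Step 8**
Reactants: 14 methyl 2-hydroxy-3,6-dimethyl-4-(triisopropylsilyloxy)benzoate; 19 5-chloro-2,4-bis(methoxymethoxy)-3,6-dimethylbenzoyl fluoride
Product: 20 methyl 4-{[5-chloro-2,4-bis(methoxymethoxy)-3,6-dimethylbenzoyl]oxy}-2-hydroxy-3,6-dimethylbenzoate
Conditions: CsF (0.2 equiv), DMF, 4 Å sieves, rt → 50 °C
Reagents that add atoms: none
Why: Fluoride-catalysed desilylative O-acylation of an aryl silyl ether by an acyl fluoride, in which fluoride cleaves the O-4'–Si bond, the phenoxide attacks the small acyl fluoride and releases fluoride again, while the 2'-OH, hydrogen-bonded to the ester and flanked on both sides, should stay unreacted.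

**Step 9**
Reactants: 20 methyl 4-{[5-chloro-2,4-bis(methoxymethoxy)-3,6-dimethylbenzoyl]oxy}-2-hydroxy-3,6-dimethylbenzoate
Product: 21 methyl 4-[(5-chloro-2,4-dihydroxy-3,6-dimethylbenzoyl)oxy]-2-hydroxy-3,6-dimethylbenzoate (CNP0106652.0)
Conditions: 3 M aq HCl, THF, 40 °C
Reagents that add atoms: none
Why: Acid-catalysed acetal hydrolysis removes both aryl MOM ethers, while the doubly ortho-substituted depside ester and the chelated methyl ester are hindered and should survive dilute acid at this temperature.

**Compound list**
1 | butane-2,3-dione (biacetyl) | CC(=O)C(C)=O | starting material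
2 | methyl (triphenylphosphoranylidene)acetate | COC(=O)C=P(c1ccccc1)(c1ccccc1)c1ccccc1 | starting material
3 | methyl (E)-3-methyl-4-oxopent-2-enoate | COC(=O)/C=C(\C)C(C)=O | intermediate
4 | methyl (E)-6,6,6-trifluoro-3-methyl-4,6-dioxohex-2-enoate (largely enolised) | COC(=O)/C=C(\C)C(=O)CC(=O)C(F)(F)F | intermediate (not isolated)
5 | methyl (E)-5-diazo-3-methyl-4-oxopent-2-enoate | COC(=O)/C=C(\C)C(=O)C=[N+]=[N-] | intermediate
6 | ethyl acetate | CCOC(C)=O | starting material
7 | lithium 1,1-dibromoprop-1-en-2-olate | CC([O-])=C(Br)Br.[Li+] | intermediate (not isolated)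
8 | lithium prop-1-yn-1-olate | CC#C[O-].[Li+] | intermediate (not isolated)
9 | triisopropyl(prop-1-yn-1-yloxy)silane | CC#CO[Si](C(C)C)(C(C)C)C(C)C | intermediate
10 | methyl (2E)-3-methyl-5-oxopenta-2,4-dienoate | COC(=O)/C=C(\C)C=C=O | intermediate (not isolated)
11 | methyl (E)-3-[3-methyl-4-oxo-2-(triisopropylsilyloxy)cyclobut-2-en-1-yl]but-2-enoate (racemic) | COC(=O)/C=C(\C)C1C(=O)C(C)=C1O[Si](C(C)C)(C(C)C)C(C)C | intermediate (not isolated)
12 | methyl (2E,4E)-3,6-dimethyl-7-oxo-5-(triisopropylsilyloxy)hepta-2,4,6-trienoate | COC(=O)/C=C(\C)/C=C(/O[Si](C(C)C)(C(C)C)C(C)C)C(C)=C=O | intermediate (not isolated)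
13 | methyl 2,5-dimethyl-6-oxo-4-(triisopropylsilyloxy)cyclohexa-2,4-diene-1-carboxylate (racemic) | COC(=O)C1C(C)=CC(O[Si](C(C)C)(C(C)C)C(C)C)=C(C)C1=O | intermediate (not isolated)
14 | methyl 2-hydroxy-3,6-dimethyl-4-(triisopropylsilyloxy)benzoate | COC(=O)c1c(C)cc(O[Si](C(C)C)(C(C)C)C(C)C)c(C)c1O | intermediate
15 | 2,4-dihydroxy-3,6-dimethylbenzoic acid (3-methylorsellinic acid) | Cc1cc(O)c(C)c(O)c1C(=O)O | starting material
16 | 5-chloro-2,4-dihydroxy-3,6-dimethylbenzoic acid | Cc1c(Cl)c(O)c(C)c(O)c1C(=O)O | intermediate
17 | methoxymethyl 5-chloro-2,4-bis(methoxymethoxy)-3,6-dimethylbenzoate | COCOC(=O)c1c(C)c(Cl)c(OCOC)c(C)c1OCOC | intermediate (not isolated)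
18 | 5-chloro-2,4-bis(methoxymethoxy)-3,6-dimethylbenzoic acid | COCOc1c(C)c(OCOC)c(Cl)c(C)c1C(=O)O | intermediate
19 | 5-chloro-2,4-bis(methoxymethoxy)-3,6-dimethylbenzoyl fluoride | COCOc1c(C)c(OCOC)c(Cl)c(C)c1C(F)=O | intermediate
20 | methyl 4-{[5-chloro-2,4-bis(methoxymethoxy)-3,6-dimethylbenzoyl]oxy}-2-hydroxy-3,6-dimethylbenzoate | COC(=O)c1c(C)cc(OC(=O)c2c(C)c(Cl)c(OCOC)c(C)c2OCOC)c(C)c1O | intermediate
21 | methyl 4-[(5-chloro-2,4-dihydroxy-3,6-dimethylbenzoyl)oxy]-2-hydroxy-3,6-dimethylbenzoate (CNP0106652.0) | COC(=O)c1c(C)cc(OC(=O)c2c(C)c(Cl)c(O)c(C)c2O)c(C)c1O | target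

**Total step count:** 9
**Longest linear sequence:** 5 steps (1, 2, 4, 8, 9; the ring A branch 5, 6, 7, 8, 9 is equally long)

**Steps most likely to fail**

Step 4 (benzannulation). Three processes can drain the cascade. Light may isomerise the enoate to the Z form, whose vinylketene can close onto its own ester carbonyl instead of meeting the alkyne. The diazo group may add as a dipole to the electron-poor alkene of a second molecule. The ketene may also be captured by the product phenol. The fallback gives up the annulation and takes ring B from the aromatic pool. It sets out from 15: the carboxyl group is esterified chemoselectively with MeI and KHCO3 in DMF to give methyl 2,4-dihydroxy-3,6-dimethylbenzoate F1. The free, non-chelated 4-hydroxyl of F1 is then silylated with iPr3SiCl and imidazole in DMF, which comes back to the route at 14.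

Step 8 (depside bond). The fluoride chain may stall because the acidic 2'-OH ties up fluoride as bifluoride. Acyl transfer to the doubly ortho-substituted carbonyl may also be slow enough for traces of water to hydrolyse the acyl fluoride, or for some acylation to occur at O-2'. The fallback replaces the catalytic chain by a stoichiometric phenoxide of a fully protected ring B. It sets out from 14: the 2'-OH is capped with NaH and MOMCl in DMF to give methyl 2-(methoxymethoxy)-3,6-dimethyl-4-(triisopropylsilyloxy)benzoate F2. The silyl group is removed with Bu4NF in THF to give methyl 4-hydroxy-2-(methoxymethoxy)-3,6-dimethylbenzoate F3. Its sodium phenoxide (NaH, THF–DMF, rt → 60 °C) is acylated with 19 to give methyl 4-{[5-chloro-2,4-bis(methoxymethoxy)-3,6-dimethylbenzoyl]oxy}-2-(methoxymethoxy)-3,6-dimethylbenzoate F4. All three MOM groups are then cleaved under the conditions of step 9, which comes back to the route at 21.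

Step 2 (diazo transfer). The amide base or the enolate may add in conjugate fashion to the doubly activated alkene and start oligomerisation instead of clean deprotonation at the acetyl methyl. The trifluoroacetylation may also go partly on oxygen. The fallback avoids the lithium enolate. It sets out from 3: soft enolisation with Me3SiOTf and Et3N in CH2Cl2 at 0 °C gives methyl (2E)-3-methyl-4-(trimethylsilyloxy)penta-2,4-dienoate F5. NBS in THF at −78 °C converts F5 into methyl (E)-5-bromo-3-methyl-4-oxopent-2-enoate F6. N,N'-Ditosylhydrazine and DBU in THF at 0 °C (N-alkylation followed by double loss of sulfinate) then turn the bromomethyl ketone into the diazomethyl ketone, which comes back to the route at 5.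

**Further compounds**
F1 | step 4 | methyl 2,4-dihydroxy-3,6-dimethylbenzoate | COC(=O)c1c(C)cc(O)c(C)c1O
F2 | step 8 | methyl 2-(methoxymethoxy)-3,6-dimethyl-4-(triisopropylsilyloxy)benzoate | COCOc1c(C)c(O[Si](C(C)C)(C(C)C)C(C)C)cc(C)c1C(=O)OC
F3 | step 8 | methyl 4-hydroxy-2-(methoxymethoxy)-3,6-dimethylbenzoate | COCOc1c(C)c(O)cc(C)c1C(=O)OC
F4 | step 8 | methyl 4-{[5-chloro-2,4-bis(methoxymethoxy)-3,6-dimethylbenzoyl]oxy}-2-(methoxymethoxy)-3,6-dimethylbenzoate | COCOc1c(C)c(OC(=O)c2c(C)c(Cl)c(OCOC)c(C)c2OCOC)cc(C)c1C(=O)OC
F5 | step 2 | methyl (2E)-3-methyl-4-(trimethylsilyloxy)penta-2,4-dienoate | COC(=O)/C=C(\C)C(=C)O[Si](C)(C)C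
F6 | step 2 | methyl (E)-5-bromo-3-methyl-4-oxopent-2-enoate | COC(=O)/C=C(\C)C(=O)CBr
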